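All runs come from a simulation with made-up constants; the scatter is artificial.

Which flask held the most bis adduct at 2.0 min, and how much did the first and the last hold?

| flask | substrate | reagent | remark | time |
|---|---|---|---|---|
| eta | 0.031 M | 0.020 M | run made earlier |  |
| gamma | 0.031 M | 0.12 M | run made earlier |  |
| beta | 0.029 M | 0.062 M | run made earlier |  |
| Tuesday's | 0.031 M | 0.0620 M |  | 2.0 min |
| Friday's | 0.060 M | 0.0150 M |  | 2.0 min |
| Monday's | 0.10 M | 0.100 M |  | 2.0 min |
| Sunday's | 0.0080 M | 0.0200 M |  | 2.0 min |
| Saturday's | 0.015 M | 0.0200 M |  | 2.0 min |

- eta (time / s: bis adduct / %, substrate / %): 15.0: 0, 84; 30.0: 5, 69; 50.0: 8, 63; 60.0: 7, 54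
- gamma (time / s: bis adduct / %, substrate / %): 10.0: 17, 38; 20.0: 41, 17; 40.0: 63, 4; 60.0: 76, 0
- beta (time / s: bis adduct / %, substrate / %): 15.0: 12, 47; 30.0: 25, 26; 50.0: 36, 19; 60.0: 44, 15

(scatter of a reading: 2 percentage points)

- a reading or a percentage of bis adduct counts all its forms, free or not

- the flasks put in order of amount of bis adduct, in percent of the substrate charged, best first, at 2.0 min (Tuesday's / Friday's / Monday's / Sunday's / Saturday's)
- the amount of bis adduct, in percent of the substrate charged of the flask you put first, at 2.0 min
- the amount of bis adduct, in percent of the substrate charged of the flask you put last, at 2.0 min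

I asked first what the reagent could pay for, and built the flask up one process at a time.

1. I began with the main step by itself: substrate + reagent → first product, one reagent each. It makes no bis adduct, so the number was zero. Friday's, with less reagent than substrate, could turn at most 25.0 % of its substrate into first product. There the reagent is the limiting reagent.

2. I added first product + reagent → bis adduct. Each bis adduct then costs two reagents. This gives the reagent cap, C = R/(2S), with R and S the charged reagent and substrate: 12.5 % for Friday's. C is the bis adduct, in percent of the substrate charged, if no reagent stopped at first product.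

3. The second step has to wait for first product, so I expected a flask that still held first product to stand below C. The last reading of the eta run fitted this. Its C was 32.3 %, but it read 7 % at 60.0 s, with 54 % of the substrate still present. Friday's has less reagent than eta, so I expected a small fraction of its C.

4. Any further step that uses no reagent leaves this balance as it stands, so I kept C for the rest. Monday's has 50.0 % and Saturday's 66.7 %. Tuesday's has 100 % and Sunday's 125 %. Friday's C is the lowest, so I put it last.

5. Tuesday's and Sunday's have a higher C than the other flasks, so I ranked these two by pace. Tuesday's has more reagent than Sunday's. The beta run, charged much like Tuesday's, already read 44 % at 60.0 s. I put Tuesday's first.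

The forecast gave Tuesday's > Sunday's > Monday's > Saturday's > Friday's, with 58 % first and 1.8 % last. It agreed with my ends and warned, “Sunday versus Monday is close”.

Tuesday's gave 55.1 % and Friday's 1.88 %, in the order Tuesday's > Sunday's > Monday's > Saturday's > Friday's.

    reagent + first product → bis adduct (k = 0.823 /M/s)
    crystals ⇌ bis adduct, rate k2*(cs2 - [bis adduct]) while solid is left; crystals form when [bis adduct] > cs2 (solubility = 15.0 mM, k = 7.88 /s)
    substrate + reagent → first product (k = 0.898 /M/s)
    bis adduct ⇌ isomer of the product (K = 0.340, k = 0.0293 /s)

Friday's had 0.194 % of its reagent left at 2.00 min, and at 20.0 min it still held 1.89 % of bis adduct. Its 1.88 % was 15.0 % of its C. The neighbour of Friday's charged with 0.060 M of reagent had a C of 50.0 %, and it held 22.8 % of bis adduct with 0.840 % of its reagent left.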